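A reading at 8.0 s falls before every sampled time, so it is reckoned here from how E grows.

| flask | G | Z | D | remark | time |
|---|---|---|---|---|---|
| theta | 0.058 M | 7.9 mM (held) | 1.7 mM | run made earlier |  |
| eta | 0.058 M | 7.9 mM (held) | 2.6 mM | run made earlier |  |
| epsilon | 0.12 M | 7.9 mM (held) | 1.2 mM | run made earlier |  |
| flask | 0.058 M | 7.9 mM (held) | 1.2 mM |  | 8.0 min |

| run | time / min | L / % | E / % |
|---|---|---|---|
| theta | 0.667 | 44.0 | 16.7 |
| theta | 1.00 | 56.9 | 27.6 |
| theta | 1.33 | 60.5 | 34.2 |
| theta | 2.50 | 61.3 | 39.0 |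
| theta | 3.00 | 60.9 | 39.0 |
| theta | 5.00 | 60.7 | 38.8 |
| theta | 8.00 | 60.7 | 39.2 |
| eta | 1.00 | 60.9 | 34.3 |
| eta | 2.50 | 61.0 | 38.8 |
| eta | 3.00 | 61.2 | 39.4 |
| eta | 5.00 | 60.8 | 38.5 |
| eta | 6.00 | 60.8 | 38.7 |
| eta | 8.00 | 61.3 | 39.2 |
| epsilon | 0.667 | 26.1 | 7.5 |
| epsilon | 1.33 | 47.8 | 22.2 |
| epsilon | 2.50 | 61.1 | 36.9 |
| epsilon | 4.00 | 60.7 | 39.0 |
| epsilon | 8.00 | 61.1 | 38.9 |

(scatter of a reading: 0.3 percentage points)

1. ratio of L to E at 8.0 s
2. ratio of L to E at 8.0 min

- at the start none of Z is in solution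

The runs end near L/E = 1.56. The reckoning here takes E to grow from L over D, pseudo-first-order at fixed D: dE/dt = κD(L − 1.56E). The first two theta readings give κ = 20.2 M⁻¹ s⁻¹, the rate of E per unit of D and per unit of L above balance. Its time 1/(κD) in the flask, 0.687 min, is shorter than 8.0 min, so the ratio there should be 1.56.

Early on, if L grows as a power of time, s = (L/E)κDt is one more than that power, and κDt at 8.0 s is 0.194. Z starts with none in solution. If L waits on one stage before it, the power is 2, so s = 3 puts the low end of the estimate for the ratio at 15.5. If L waits on dissolved Z as well, the power is at most 3, so s = 4 puts the high end at 20.6. Epsilon, with the same D but more G, reads s = 3.38 at 0.667 min, a later time, so that reading serves as a guide to the size of s and no more.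

The forecast gives 11 (7.5 to 20) and 1.56 (1.53 to 1.59), adding that “Any start-up lag from Z dissolving would push this higher”. Its 11 stands lower than this bracket.

The flask gives 17.4 at 8.0 s and 1.56 at 8.0 min.

    G + D → D + Q (k = 25.0 M⁻¹ s⁻¹)
    J + D + Q → D + L (k = 17000 M⁻² s⁻¹)
    Z ⇌ J, rate k3*(csat - [J]) (kL = 0.170 s⁻¹)
    L + D ⇌ E + D, rate k4*[D]*[L] forward; the back reaction follows from the equilibrium constant (K = 0.640, k = 20.0 M⁻¹ s⁻¹)

The forward step from L to E alone, with the way back not counted and D as charged, has a half-life of 0.48 min, shorter than 8.0 min. Reckoned with κ, the flask's ratio at 8.0 s gives s = 3.37, above 3 and below 4.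

With 0.0020 M of D, the same reckoning with κ puts the ratio at 8.0 s between 9.28 and 12.4. That neighbour flask gives 9.79.

The runs stem from a simulated flask with constants of no real substance; the scatter is artificial.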